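The earlier runs and the new flask were computed for substances that don't exist, and the scatter is random.

**Counting ligand.** Each complex with three exchanged has taken up 3 incoming ligands. So a flask's ligand ceiling, as a fraction of the starting complex charged, is its equivalents of ligand divided by 3: 66.7% for teal, 100% for ochre and 133% for grey. Grey's figure counts ligand only, and it is more than the complex charged.

common to all: starting complex 0.50 mM
- theta: incoming ligand 1.4 mM; run made earlier
- beta: incoming ligand 2.9 mM; run made earlier
- teal: incoming ligand 1.00 mM; time 2.0 min
- ochre: incoming ligand 1.50 mM; time 2.0 min
- grey: incoming ligand 2.00 mM; time 2.0 min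

- theta (time / s: complex with three exchanged / %, complex with one exchanged / %): 12.0: 3, 11; 25.0: 17, 6; 40.0: 24, 6; 50.0: 32, 3; 60.0: 37, 4
- beta (time / s: complex with three exchanged / %, complex with one exchanged / %): 10.0: 15, 10; 15.0: 22, 4; 30.0: 49, 3; 40.0: 65, 1; 60.0: 71, 4

(each reading ± 1.5 percentage points)

- how much complex with three exchanged is there at the end, in percent of the starting complex charged: for each flask in turn (teal, ochre, grey)

- the numbers in the tables scatter with a standard deviation of 1.5 percentage points

**Two times.** Per equivalent of ligand charged, the complex with three exchanged climbs at 0.00253 s⁻¹ in theta, from first to last reading, and at 0.00293 s⁻¹ in beta, from first to third. We freeze this slope at the mean, 0.00273 s⁻¹, and let the ligand fall. We count 3 units of ligand for each unit of product, so in this reckoning the ligand decays in a pseudo-first-order way. Its use-up time, one over 3 times the frozen slope, is 122 s. The ligand charge cancels out of this reckoned time.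

The other time is the run itself, 2.0 min, and their ratio is 0.984. The share of the ceiling reached is one minus the exponential of minus that ratio, 62.6%. Our reckoning, which holds the complex side fixed, therefore gives 41.7%, 62.6% and 83.4%.

**The forecast.** The forecast reaches its figures by “Scaling the plateau with ligand, or using an equilibrium constant fitted to beta” and gives 30%, 43% and 55%. Our figures are higher than the forecast's in teal, in ochre and in grey.

**The flasks.** Teal, ochre and grey give 34.1%, 57.8% and 72.9%.

    starting complex + incoming ligand → leaving ligand + complex with one exchanged (k = 38.7 M⁻¹ s⁻¹)
    complex with one exchanged + incoming ligand → leaving ligand + complex with two exchanged (k = 167 M⁻¹ s⁻¹)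
    complex with two exchanged + incoming ligand → leaving ligand + complex with three exchanged (k = 36.5 M⁻¹ s⁻¹)
    complex with three exchanged + incoming ligand → leaving ligand + complex with four exchanged (k = 1.22 M⁻¹ s⁻¹)
    starting complex ⇌ dormant form (K = 0.618, k = 0.161 s⁻¹)
    complex with one exchanged → over-reaction product (k = 0.0166 s⁻¹)

Ochre at the asked time also holds 15.4% as complex with two exchanged. Against their ligand ceilings, the results are 51.2%, 57.8% and 54.7%, where our share was 62.6%. Put to use once more, 122 s reckons ochre after 1.00 min at 38.8%, and ochre then holds 39.6% of complex with three exchanged.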